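Remark: the cyclohexene atoms are called C1' (aroyl-bearing), C2' (prenyl-bearing), C3' (methyl-bearing, sp2), C4', C5' and C6' (phenyl-bearing). The SMILES corresponds to (1'R,2'S,6'R): aroyl trans to phenyl and cis to prenyl. Compounds 1, 2, 4, 16 and 21 are taken to be commercial.

## The problem

The target 23 is a cyclohex-3-ene with three contiguous stereocentres, C1' (R, aroyl), C2' (S, prenyl) and C6' (R, phenyl), a trisubstituted C3'(Me)=C4' alkene, and a ketone linking C1' to C8 of a 7-hydroxy-5-methoxy-2,2-dimethyl-2H-chromene. In the half-chair the aroyl and phenyl groups are equatorial and the prenyl group is pseudoaxial, away from the C3' methyl group. C1' is α to the ketone and can be lost by enolisation, whereas C2' and C6' are fixed once made and stand 1,3 to each other across C1'; only C6' can reasonably be made alone, and it must then control the others. The ring alkene must end at C3'=C4', out of conjugation, and it, the prenyl alkene and the chromene alkene rule out hydrogenation, strong Lewis acids and strong protic acid late in the route. The ketone is flanked by two ortho oxygens on one side and two substituted ring carbons on the other, so the aryl–carbonyl bond is hard to make, and the pattern of acyl, OH, OMe and pyran oxygen on the arene must be unambiguous; in the 2,6-dihydroxy-4-methoxyphenyl ketone 20 the two ortho positions are equivalent, so pyran annulation has a single outcome. The feature that makes the key step possible is the array ketone carbon–C1'–C2'–C3'=C4', a γ,δ-unsaturated carbonyl unit in which C4' is tied back to C1' by only C5'–C6'. Joining the acyl oxygen to C4' therefore gives a six-membered lactone ring (O, C=O, C1', C6', C5', C4') with the C3'=C2' alkene exocyclic at C4', an allyl ester set up for a [3,3] shift that forms C1'–C2'. In that lactone C6' carries two CH2–C(O) arms, which traces it to prochiral 3-phenylglutaric anhydride 4.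

## Retrosynthesis

23 ⇒ 20 + 21. The pyran bonds O1–C2 and C4–C4a are cut, giving the 2,6-dihydroxy-4-methoxyphenyl ketone 20 and 3-methylbut-2-enal 21. Closing the pyran last keeps the acid-labile chromene out of every organometallic and acidic step and makes the arene symmetric for all earlier chemistry. The alternative of carrying the chromene through would need a C8-metalated chromene of defined regiochemistry. The forward reaction must stop after one annulation.

20 ⇒ 19 ⇒ 15 + 18. After removal of two MOM groups (19), the aryl–C(=O) bond is cut to Weinreb amide 15 and aryllithium 18, which comes by lithiation of bis-MOM ether 17, made from 5-methoxyresorcinol 16. Friedel–Crafts or Fries acylation of the phenol would be regiorandom and acidic; 18 is a symmetric nucleophile, so no regiochemistry arises. Amide 15 comes from acid 13 through acyl imidazolide 14. The forward reaction must add once to a hindered acyl donor without enolising C1'.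

13 ⇒ 10 (through 12 and 11). C1'–C2' is cut, the carboxyl oxygen is joined to C4' and the alkene is moved to C3'=C2' (E): this is the retro-Ireland–Claisen to lactone 10. The neighbouring cuts C1'–C2' plus C5'–C6' (the [4+2] pair) demand intermolecular regio-, endo/exo and facial selection. The single C1'–C2' bond, made intramolecularly through a forced boat, replaces these by two properties of the precursor: a cis-1,3 relation in a δ-lactone and an E alkene. Lactone 10 has two non-adjacent stereocentres instead of three contiguous ones. Its ketene acetal 11 is formally the hetero-Diels–Alder adduct of a silyl cinnamate with the vinyl group of ocimene, here made with defined configuration. The forward reaction must enolise and silylate the lactone cleanly, and the [3,3] shift must outrun cycloreversion.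

10 ⇒ 8 (through 9). The lactone acyl–O bond is cut and C4' is returned to a ketone, giving keto ester 8. The C4' configuration then becomes a reagent-controlled reduction of an α-methyl enone, a well-behaved substrate class; adding an alkenyl metal to an aldehyde would rely on weak 1,3-induction from C6'. The forward step needs facial selectivity at C4' and lactonisation without ionising the allylic alcohol 9.

8 ⇒ 5 + 3 (through 6 and 7), 3 ⇒ 1 + 2. The acyl–alkenyl bond C4'–C3' is cut to acid chloride 6 (from hemiester 5) and alkenylzirconocene 7. The E-trisubstituted alkene is thus made by syn-hydrometalation of the 2-alkyne 3 and not by an olefination that would need separation. Enyne 3 comes from prenyl bromide 1 and propynylmagnesium bromide 2. The forward step needs regioselective Zr–H addition and acylation in the presence of the methyl ester.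

5 ⇒ 4. The two CH2–C(=O) arms at C6' are made identical, giving 3-phenylglutaric anhydride 4. Enantioselective methanolysis sets C6', the only stereocentre that has to be made by itself, and at the same time differentiates the arm that becomes C5'–C4' from the arm that becomes C1' and the ketone carbon.

## Roads not taken

Alternative 1: cut C1'–C2' and C5'–C6' together, the Diels–Alder reaction of chromene chalcone A1 with (E)-β-ocimene A2 under a chiral Lewis acid bound to the peri-hydroxy ketone. This is the shortest route and the one most chemists would draw. It leaves four selectivities to one intermolecular transition state.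
- Regiochemistry: the C4 alkyl terminus of A2 directs the acyl-bearing carbon next to it, as in 23, but the C3 methyl group directs the other way.
- Endo/exo selectivity decides C2'.
- Facial selectivity decides the absolute configuration and must be induced on an electron-rich, hindered dienophile by a chiral Lewis acid.
- Only the E isomer of A2 can react.

The chosen plan is longer but turns each of these into a structural constraint: connectivity for regiochemistry, alkene geometry and a forced boat for C1'/C2', and a stereocentre set by desymmetrisation for the absolute sense.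

Alternative 2: cut C3'=C4' by ring-closing metathesis of the open-chain diene A3. A3 needs its three contiguous stereocentres built in a chain, where C6' can steer C1' and C2' only by 1,2-induction. In the metathesis the isopropenyl group is the slow partner while the prenyl and chromene alkenes of A3 are competing sites. The chosen plan closes the same ring with a bond (C1'–C2') whose formation is itself the stereo-defining event.

Alternative 3: cut C1'–C2' by a 6-endo intramolecular Michael addition of the ester enolate of 8 onto its own enone, giving cyclohexanone A4, followed by conversion of the C4' ketone into the C3'=C4' alkene through an enol triflate and reduction. The ring would close while C3' is still sp3, so the preferred arrangement is all-equatorial, with prenyl trans to the ester. This is the wrong C2' configuration, because the pseudoaxial prenyl group of 23 is favoured only once C3' is sp2. The Michael addition is reversible, a throwaway stereocentre is made at C3', and two more redox steps with an enolisation regiochemistry problem (C3' versus C5') are needed. The [3,3] shift sets C2' kinetically and delivers the alkene in place.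

Key step: step 5

## Route

Step 1
Reactants: 1 prenyl bromide (1-bromo-3-methylbut-2-ene); 2 prop-1-yn-1-ylmagnesium bromide
Product: 3 2-methylhept-2-en-5-yne
Conditions: CuBr·SMe2 (5 mol%), THF, 0 °C → rt
Reagents that add atoms: none
Why: Cu(I)-catalysed coupling of an alkynyl Grignard reagent with a primary allylic bromide; the alkynylcopper should attack the unhindered CH2 (SN2) in preference to the tertiary γ-carbon, giving the skipped enyne.

Step 2
Reactants: 4 3-phenylglutaric anhydride
Product: 5 (3R)-5-methoxy-5-oxo-3-phenylpentanoic acid
Conditions: MeOH (10 equiv), cinchona-alkaloid-derived bifunctional sulfonamide catalyst (10 mol%), MTBE, rt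
Reagents that add atoms: methanol, CO
Why: Organocatalytic enantioselective alcoholysis (desymmetrisation) of a prochiral cyclic anhydride: the quinuclidine activates methanol and the hydrogen-bond donor selects one enantiotopic carbonyl, which sets C6'; the quinine- or quinidine-derived pseudoenantiomer is chosen so that the (R)-hemiester forms, and the acid can be enriched further as a crystalline amine salt.

Step 3
Reactants: 5 (3R)-5-methoxy-5-oxo-3-phenylpentanoic acid; 3 2-methylhept-2-en-5-yne
Product: 8 methyl (3R,6E)-6,10-dimethyl-5-oxo-3-phenylundeca-6,9-dienoate, via acid chloride 6 (not isolated), via alkenylzirconocene 7 (not isolated)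
Conditions: 5, (COCl)2, cat. DMF, CH2Cl2, 0 °C, evaporate; 3, Cp2Zr(H)Cl (1.1 equiv), THF, rt → 40 °C; combine, CuBr·SMe2 (10 mol%), THF, 0 °C → rt
Reagents that add atoms: none
Why: syn-Hydrozirconation of the 2-alkyne should place Zr on the methyl-bearing carbon (less hindered end, equilibrated by the slight excess of Zr–H), and Cu(I)-catalysed acylation of the alkenylzirconocene by the acid chloride proceeds with retention to the (E)-α-methyl enone; the methyl ester and the trisubstituted alkene are inert to both reagents.

Step 4
Reactants: 8 methyl (3R,6E)-6,10-dimethyl-5-oxo-3-phenylundeca-6,9-dienoate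
Product: 10 (4R,6R)-6-[(2E)-6-methylhepta-2,5-dien-2-yl]-4-phenyloxan-2-one, via hydroxy ester 9 (not isolated)
Conditions: (S)-Me-CBS (20 mol%), catecholborane, toluene, −78 °C; MeOH quench, aq. NaOH wash; then PPTS (cat.), toluene, 60 °C
Reagents that add atoms: none
Why: Corey–Bakshi–Shibata reduction of an α-methyl enone, in which the alkenyl group is the large substituent, so the (S)-catalyst should give the (5R)-allylic alcohol under reagent control; catecholborane at −78 °C leaves alkenes and ester alone, and mild acid-catalysed transesterification closes the δ-lactone with alkenyl and phenyl groups cis (both equatorial).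

Step 5
Reactants: 10 (4R,6R)-6-[(2E)-6-methylhepta-2,5-dien-2-yl]-4-phenyloxan-2-one
Product: 13 (1R,2S,6R)-3-methyl-2-(3-methylbut-2-en-1-yl)-6-phenylcyclohex-3-ene-1-carboxylic acid, via silyl ketene acetal 11 (not isolated), via silyl ester 12 (not isolated)
Conditions: LDA, TMSCl–Et3N, THF, −78 °C → rt; then toluene, 100 °C; 1 M HCl
Reagents that add atoms: none
Why: LDA with in-situ silylation converts the lactone into the cyclic silyl ketene acetal 11, in which C1'=C(OSi)–O–C4'–C3'=C2' is an allyl vinyl ether; heating triggers the [3,3]-sigmatropic (Ireland–Claisen) shift that breaks O–C4', forms C1'–C2' and moves the alkene to C3'=C4', and work-up hydrolyses silyl ester 12 to 13. The closest known reaction type is the Ireland–Claisen ring contraction of 6-alkenyl δ-lactones and 6-alkenyl-1,4-dioxan-2-ones to cyclohexene- and dihydropyran-carboxylic acids. The carbocycle C1'–C6' is closed by this one bond in a suprafacial, SN2'-like sense: four lactone atoms (C1', C6', C5', C4') are kept, C3' and C2' are drawn into the ring, and because ketene acetal and allylic carbon share a six-membered ring the transition state can only be a boat shaped like bicyclo[2.2.2]octene. C1': the alkenyl arm can reach only the face of the ketene acetal on which it stands, and as it is cis to the phenyl group the carboxyl carbon is left anti to phenyl (1',6'-trans). C2': with the ketene acetal geometry fixed by the ring and the alkene E, the boat places the prenyl CH2 on the side of the carboxyl bridge (1',2'-cis), so the (R) centre at C4' is traded for (2'S) while C4' becomes sp2. The step needs no selectivity of its own beyond clean O-silylation: the diastereomer is decided by the cis configuration of 10 and the E purity of its alkene, the position of the ring alkene by the shift itself, and C6' is not touched. The internal TMSCl quench at −78 °C keeps the lactone enolate from self-condensation, and the moderate temperature is chosen to stay clear of cycloreversion of the dihydropyran ring of 11.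

Step 6
Reactants: 13 (1R,2S,6R)-3-methyl-2-(3-methylbut-2-en-1-yl)-6-phenylcyclohex-3-ene-1-carboxylic acid
Product: 15 (1R,2S,6R)-N-methoxy-N,3-dimethyl-2-(3-methylbut-2-en-1-yl)-6-phenylcyclohex-3-ene-1-carboxamide, via acyl imidazolide 14 (not isolated)
Conditions: CDI, CH2Cl2, rt; then MeNH(OMe)·HCl, rt → 35 °C
Reagents that add atoms: N,O-dimethylhydroxylamine hydrochloride, CNOC.Cl
Why: Amide formation through the acyl imidazolide under near-neutral conditions, which avoids HCl (alkenes) and strong base (C1'); the Weinreb amide is the acyl donor for a single aryl addition.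

Step 7
Reactants: 16 5-methoxyresorcinol (5-methoxybenzene-1,3-diol)
Product: 17 1-methoxy-3,5-bis(methoxymethoxy)benzene
Conditions: NaH, MOMCl, DMF, 0 °C → rt
Reagents that add atoms: chloromethyl methyl ether (MOMCl), COCCl
Why: Williamson etherification of both phenoxides; the MOM ethers direct the lithiation of step 8 and come off under the mild acid of step 9.

Step 8
Reactants: 17 1-methoxy-3,5-bis(methoxymethoxy)benzene; 15 (1R,2S,6R)-N-methoxy-N,3-dimethyl-2-(3-methylbut-2-en-1-yl)-6-phenylcyclohex-3-ene-1-carboxamide
Product: 19 [4-methoxy-2,6-bis(methoxymethoxy)phenyl][(1R,2S,6R)-3-methyl-2-(3-methylbut-2-en-1-yl)-6-phenylcyclohex-3-en-1-yl]methanone, via aryllithium 18 (not isolated)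
Conditions: 17 (3.3 equiv), n-BuLi (3.0 equiv), THF, 0 °C → rt; then 15, −78 → 0 °C; aq. NH4Cl
Reagents that add atoms: none
Why: Directed ortho-metalation at the position flanked by two OMOM groups (the doubly activated site), then Weinreb ketone synthesis; the N-methoxy amide stops at single addition and releases the ketone only on work-up, so C1' is never exposed to base as a ketone.

Step 9
Reactants: 19 [4-methoxy-2,6-bis(methoxymethoxy)phenyl][(1R,2S,6R)-3-methyl-2-(3-methylbut-2-en-1-yl)-6-phenylcyclohex-3-en-1-yl]methanone
Product: 20 (2,6-dihydroxy-4-methoxyphenyl)[(1R,2S,6R)-3-methyl-2-(3-methylbut-2-en-1-yl)-6-phenylcyclohex-3-en-1-yl]methanone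
Conditions: HCl (cat.), MeOH, 40 °C
Reagents that add atoms: none
Why: Acid-catalysed acetal exchange with methanol; both MOM ethers are ortho to the carbonyl and should cleave under conditions mild enough to leave the two trisubstituted alkenes alone. The product is the (1'R,2'S,6'R) enantiomer of panduratin A.

Step 10
Reactants: 20 (2,6-dihydroxy-4-methoxyphenyl)[(1R,2S,6R)-3-methyl-2-(3-methylbut-2-en-1-yl)-6-phenylcyclohex-3-en-1-yl]methanone; 21 3-methylbut-2-enal
Product: 23 (7-hydroxy-5-methoxy-2,2-dimethyl-2H-chromen-8-yl)[(1R,2S,6R)-3-methyl-2-(3-methylbut-2-en-1-yl)-6-phenylcyclohex-3-en-1-yl]methanone, via o-quinone methide 22 (not isolated)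
Conditions: 21 (1.2 equiv), EDDA (20 mol%), toluene, 100 °C
Reagents that add atoms: none
Why: Knoevenagel-type condensation of the iminium ion of 21 at the aryl carbon ortho to one OH and para to the other, loss of water to o-quinone methide 22, and oxa-6π electrocyclisation; the two ortho positions and the two OH groups of 20 are equivalent by rotation about the aryl–CO bond, so only the chromene with the acyl group between O1 and the 7-OH can form, and no new stereocentre arises.

## Compound list

1 | prenyl bromide (1-bromo-3-methylbut-2-ene) | CC(C)=CCBr | starting material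
2 | prop-1-yn-1-ylmagnesium bromide | CC#C[Mg]Br | starting material
3 | 2-methylhept-2-en-5-yne | CC#CCC=C(C)C | intermediate
4 | 3-phenylglutaric anhydride (4-phenyloxane-2,6-dione) | O=C1CC(c2ccccc2)CC(=O)O1 | starting material
5 | (3R)-5-methoxy-5-oxo-3-phenylpentanoic acid | COC(=O)C[C@H](c1ccccc1)CC(=O)O | intermediate
6 | methyl (3S)-5-chloro-5-oxo-3-phenylpentanoate (acid chloride; not isolated) | COC(=O)C[C@H](c1ccccc1)CC(=O)Cl | intermediate
7 | chlorobis(cyclopentadienyl)[(2E)-6-methylhepta-2,5-dien-2-yl]zirconium (not isolated) | C/C([Zr](Cl)(C1C=CC=C1)C1C=CC=C1)=C\CC=C(C)C | intermediate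
8 | methyl (3R,6E)-6,10-dimethyl-5-oxo-3-phenylundeca-6,9-dienoate | COC(=O)C[C@H](c1ccccc1)CC(=O)/C(C)=C/CC=C(C)C | intermediate
9 | methyl (3R,5R,6E)-5-hydroxy-6,10-dimethyl-3-phenylundeca-6,9-dienoate (not isolated) | COC(=O)C[C@H](c1ccccc1)C[C@@H](O)/C(C)=C/CC=C(C)C | intermediate
10 | (4R,6R)-6-[(2E)-6-methylhepta-2,5-dien-2-yl]-4-phenyloxan-2-one | O=C1C[C@H](c2ccccc2)C[C@H](/C(C)=C/CC=C(C)C)O1 | intermediate
11 | trimethyl({(2R,4R)-2-[(2E)-6-methylhepta-2,5-dien-2-yl]-4-phenyl-3,4-dihydro-2H-pyran-6-yl}oxy)silane (not isolated) | C[Si](C)(C)OC1=C[C@H](c2ccccc2)C[C@H](/C(C)=C/CC=C(C)C)O1 | intermediate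
12 | trimethylsilyl (1R,2S,6R)-3-methyl-2-(3-methylbut-2-en-1-yl)-6-phenylcyclohex-3-ene-1-carboxylate (not isolated) | C[Si](C)(C)OC(=O)[C@@H]1[C@H](CC=C(C)C)C(C)=CC[C@H]1c2ccccc2 | intermediate
13 | (1R,2S,6R)-3-methyl-2-(3-methylbut-2-en-1-yl)-6-phenylcyclohex-3-ene-1-carboxylic acid | OC(=O)[C@@H]1[C@H](CC=C(C)C)C(C)=CC[C@H]1c2ccccc2 | intermediate
14 | (1H-imidazol-1-yl)[(1R,2S,6R)-3-methyl-2-(3-methylbut-2-en-1-yl)-6-phenylcyclohex-3-en-1-yl]methanone (not isolated) | O=C(n1ccnc1)[C@@H]2[C@H](CC=C(C)C)C(C)=CC[C@H]2c3ccccc3 | intermediate
15 | (1R,2S,6R)-N-methoxy-N,3-dimethyl-2-(3-methylbut-2-en-1-yl)-6-phenylcyclohex-3-ene-1-carboxamide | CON(C)C(=O)[C@@H]1[C@H](CC=C(C)C)C(C)=CC[C@H]1c2ccccc2 | intermediate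
16 | 5-methoxyresorcinol (5-methoxybenzene-1,3-diol) | COc1cc(O)cc(O)c1 | starting material
17 | 1-methoxy-3,5-bis(methoxymethoxy)benzene | COCOc1cc(OC)cc(OCOC)c1 | intermediate
18 | [4-methoxy-2,6-bis(methoxymethoxy)phenyl]lithium (not isolated) | [Li]c1c(OCOC)cc(OC)cc1OCOC | intermediate
19 | [4-methoxy-2,6-bis(methoxymethoxy)phenyl][(1R,2S,6R)-3-methyl-2-(3-methylbut-2-en-1-yl)-6-phenylcyclohex-3-en-1-yl]methanone | COCOc1cc(OC)cc(OCOC)c1C(=O)[C@@H]2[C@H](CC=C(C)C)C(C)=CC[C@H]2c3ccccc3 | intermediate
20 | (2,6-dihydroxy-4-methoxyphenyl)[(1R,2S,6R)-3-methyl-2-(3-methylbut-2-en-1-yl)-6-phenylcyclohex-3-en-1-yl]methanone | COc1cc(O)c(C(=O)[C@@H]2[C@H](CC=C(C)C)C(C)=CC[C@H]2c3ccccc3)c(O)c1 | intermediate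
21 | 3-methylbut-2-enal | CC(C)=CC=O | starting material
22 | o-quinone methide from 20 and 21, 6-(3-methylbut-2-en-1-ylidene)cyclohexa-2,4-dienone form (not isolated) | COC1=CC(O)=C(C(=O)[C@@H]2[C@H](CC=C(C)C)C(C)=CC[C@H]2c3ccccc3)C(=O)C1=CC=C(C)C | intermediate
23 | (7-hydroxy-5-methoxy-2,2-dimethyl-2H-chromen-8-yl)[(1R,2S,6R)-3-methyl-2-(3-methylbut-2-en-1-yl)-6-phenylcyclohex-3-en-1-yl]methanone | COc1cc(O)c(C(=O)[C@@H]2[C@H](CC=C(C)C)C(C)=CC[C@H]2c2ccccc2)c2c1C=CC(C)(C)O2 | target

## Step count and risks

Total: 10 steps. Longest linear sequence: 8 steps (steps 2, 3, 4, 5, 6, 8, 9, 10, from 4 to 23); steps 1 and 7 are side branches.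

Step 5 (key step). The boat-shaped shift requires the alkenyl arm and the phenyl group to move together onto pseudoaxial positions over the ketene acetal. If the shift is slow at temperatures the trimethylsilyl ketene acetal tolerates, C-silylation, hydrolysis back to the lactone, cycloreversion of the dihydropyran ring or ionisation of the allylic C4'–O bond (loss of chirality transfer) may compete. Fallback: the same C1'–C2' bond is made at the ketone oxidation level. Lactone 10 is treated at −78 °C with aryllithium 18 (generated from 17 as in step 8), which adds to the unhindered lactone carbonyl to give the lactol F1. Acid-catalysed dehydration (PPTS, toluene, molecular sieves) gives the cyclic enol ether F2. Heating F2 (about 180–200 °C, base-washed sealed vessel, trace of amine) effects the thermal Claisen rearrangement of a 2-alkenyl-3,4-dihydro-2H-pyran to a 4-acylcyclohexene, a known reaction type that runs through the same boat array and should therefore give the same stereochemical result. The product is ketone 19, where the route is rejoined; this also bypasses steps 6 and 8.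

Step 3. Three processes may interfere:
- incomplete regiocontrol in the Zr–H addition, since the two alkyne ends differ only as methyl versus primary alkyl;
- alkoxy exchange between the ester and acid chloride ends of 6 through a cyclic acyloxonium ion, which would erode the configuration at C6';
- reduction of the acid chloride by residual Zr–H.

Fallback: hemiester 5 is converted into the S-ethyl thioester F3 (EtSH, DCC, DMAP), which cannot scramble. Enyne 3 is converted by hydrozirconation and iodinolysis into the alkenyl iodide F4, which is freed from its regioisomer by distillation or chromatography. F4 is turned into the alkenylzinc chloride F5 (t-BuLi, then ZnCl2), and Pd-catalysed thioester–organozinc (Fukuyama) coupling of F5 with F3 gives 8, where the route is rejoined.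

Step 8. Addition of a 2,6-disubstituted aryllithium to an amide carbonyl flanked by two substituted ring carbons may be slow. Base-induced loss of formaldehyde from the N-methoxy group, deprotonation at C1' with epimerisation on quench, or lithiation of 17 next to the methoxy group could then compete. Fallback: amide 15 is reduced (DIBAL-H, −78 °C) to the aldehyde F6, a smaller and more reactive electrophile. Addition of 18 gives the carbinol F7 as a mixture at the carbinol centre, which does not matter, and Dess–Martin oxidation gives 19, where the route is rejoined.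

Step 10. A second annulation at the remaining C–H/OH pair may follow the first. The condensation may also be slow because both phenols are hydrogen-bonded to the ketone, and prolonged heating with the amine salt could enolise C1'. Fallback: 20 is mono-O-alkylated with 3-chloro-3-methylbut-1-yne (DBU, cat. CuCl2, MeCN, 0 °C) to the aryl 1,1-dimethylpropargyl ether F8. Heating F8 (xylene, 140 °C) brings about propargyl Claisen rearrangement to the only free ortho carbon, 1,5-hydrogen shift and oxa-6π electrocyclisation. Because the two OH groups are equivalent, this gives the same chromene 23.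

Further compounds

F1 | step 5 | (4R,6R)-2-[4-methoxy-2,6-bis(methoxymethoxy)phenyl]-6-[(2E)-6-methylhepta-2,5-dien-2-yl]-4-phenyloxan-2-ol (lactol, anomeric centre undefined) | COCOc1cc(OC)cc(OCOC)c1C1(O)C[C@H](c2ccccc2)C[C@H](/C(C)=C/CC=C(C)C)O1
F2 | step 5 | (2R,4R)-6-[4-methoxy-2,6-bis(methoxymethoxy)phenyl]-2-[(2E)-6-methylhepta-2,5-dien-2-yl]-4-phenyl-3,4-dihydro-2H-pyran | COCOc1cc(OC)cc(OCOC)c1C1=C[C@H](c2ccccc2)C[C@H](/C(C)=C/CC=C(C)C)O1
F3 | step 3 | methyl (3S)-5-(ethylsulfanyl)-5-oxo-3-phenylpentanoate | COC(=O)C[C@H](c1ccccc1)CC(=O)SCC
F4 | step 3 | (2E)-2-iodo-6-methylhepta-2,5-diene | C/C(I)=C\CC=C(C)C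
F5 | step 3 | chloro[(2E)-6-methylhepta-2,5-dien-2-yl]zinc | C/C([Zn]Cl)=C\CC=C(C)C
F6 | step 8 | (1R,2S,6R)-3-methyl-2-(3-methylbut-2-en-1-yl)-6-phenylcyclohex-3-ene-1-carbaldehyde | O=C[C@@H]1[C@H](CC=C(C)C)C(C)=CC[C@H]1c2ccccc2
F7 | step 8 | [4-methoxy-2,6-bis(methoxymethoxy)phenyl][(1R,2S,6R)-3-methyl-2-(3-methylbut-2-en-1-yl)-6-phenylcyclohex-3-en-1-yl]methanol (carbinol centre undefined) | COCOc1cc(OC)cc(OCOC)c1C(O)[C@@H]2[C@H](CC=C(C)C)C(C)=CC[C@H]2c3ccccc3
F8 | step 10 | {2-hydroxy-4-methoxy-6-[(2-methylbut-3-yn-2-yl)oxy]phenyl}[(1R,2S,6R)-3-methyl-2-(3-methylbut-2-en-1-yl)-6-phenylcyclohex-3-en-1-yl]methanone | COc1cc(O)c(C(=O)[C@@H]2[C@H](CC=C(C)C)C(C)=CC[C@H]2c3ccccc3)c(OC(C)(C)C#C)c1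
A1 | alternative 1 | (2E)-1-(7-hydroxy-5-methoxy-2,2-dimethyl-2H-chromen-8-yl)-3-phenylprop-2-en-1-one | COc1cc(O)c(C(=O)/C=C/c2ccccc2)c2c1C=CC(C)(C)O2
A2 | alternative 1 | (E)-β-ocimene ((3E)-3,7-dimethylocta-1,3,6-triene) | C=C/C(C)=C/CC=C(C)C
A3 | alternative 2 | 1-(7-hydroxy-5-methoxy-2,2-dimethyl-2H-chromen-8-yl)-6-methyl-2-(1-phenylbut-3-en-1-yl)-3-(prop-1-en-2-yl)hept-5-en-1-one (configuration as in 23) | COc1cc(O)c(C(=O)[C@H]([C@H](CC=C(C)C)C(C)=C)[C@@H](CC=C)c2ccccc2)c2c1C=CC(C)(C)O2
A4 | alternative 3 | methyl 3-methyl-2-(3-methylbut-2-en-1-yl)-4-oxo-6-phenylcyclohexane-1-carboxylate (all-equatorial isomer) | O=C1C[C@@H](c2ccccc2)[C@H](C(=O)OC)[C@@H](CC=C(C)C)[C@@H]1C
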